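**Retrosynthetic overview**
1. Bought building blocks: acetophenone 1 (A ring, already carrying the 7,8-dimethoxy pattern and the future O1) and aldehyde 2 (B ring, complete).
2. Chalcone 3 comes from 1 + 2 by Claisen–Schmidt condensation (the only C–C bond made).
3. O1–C2 disconnection: flavone 5 comes from 3 through flavanone 4 by oxidative oxa-Michael ring closure; the pyranone C ring is formed here.
4. C5–O disconnection: target 9 comes from 5 through boron intermediates 6–8 by carbonyl-directed C5–H borylation and oxidation, as the last step.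
5. Ring order: A and B rings bought intact, C ring closed second, 5-OH installed last.

Assumption: the target SMILES has no stereocentre (the molecule is achiral), so there is no enantiomer to select; 1 and 2 are taken as catalogue compounds.

**Step 1**
Reactants: 1 1-(2-hydroxy-3,4-dimethoxyphenyl)ethan-1-one; 2 4-hydroxy-2,3-dimethoxybenzaldehyde
Product: 3 (E)-1-(2-hydroxy-3,4-dimethoxyphenyl)-3-(4-hydroxy-2,3-dimethoxyphenyl)prop-2-en-1-one
Conditions: 50% aq KOH (10 equiv), EtOH, rt, 72 h; then 2 M HCl to pH 3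
Reagents that add atoms: none
Why: Claisen–Schmidt condensation: the ketone enolate adds to the aldehyde and E1cB loss of water gives the thermodynamically favoured E enone (no stereocentre), both phenols ride through as phenoxides, and the large excess of base with a long reaction time offsets the lower electrophilicity of the 4-oxido aldehyde.

**Step 2**
Reactants: 3 (E)-1-(2-hydroxy-3,4-dimethoxyphenyl)-3-(4-hydroxy-2,3-dimethoxyphenyl)prop-2-en-1-one
Product: 5 4'-hydroxy-7,8,2',3'-tetramethoxyflavone, via flavanone 4 (not isolated)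
Conditions: I2 (10 mol%), DMSO, 130 °C, 3 h
Reagents that add atoms: none
Why: Iodine/DMSO oxidative cyclisation of a 2'-hydroxychalcone: 6-endo oxa-Michael addition of the 2'-OH forms the O1–C2 bond (racemic flavanone 4), α-iodination and loss of HI then give the chromone while DMSO reoxidises HI to I2, so the transient C2 centre is erased and the free 4'-phenol and the methyl ethers are untouched.

**Step 3**
Reactants: 5 4'-hydroxy-7,8,2',3'-tetramethoxyflavone
Product: 9 5,4'-dihydroxy-7,8,2',3'-tetramethoxyflavone, via 4'-O-Bpin flavone 6 (not isolated), via 5-Bpin 4'-O-Bpin flavone 7 (not isolated), via 5,4'-bis(O-Bpin) flavone 8 (not isolated)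
Conditions: (i) HBpin (1.1 equiv), [Ir(OMe)(cod)]2 (2.5 mol%), AsPh3 (10 mol%), mesitylene, rt, 30 min; (ii) B2pin2 (1.5 equiv), 110 °C, 16 h; (iii) THF, aq NaHCO3, 30% H2O2 (3 equiv), 0 °C → rt, 1 h
Reagents that add atoms: hydrogen peroxide, OO (gives the C5 oxygen of 9); pinacolborane, CC1(C)OBOC1(C)C, and bis(pinacolato)diboron, CC1(C)OB(OC1(C)C)B1OC(C)(C)C(C)(C)O1 (their Bpin groups are in intermediates 6–8 only and are gone in 9)
Why: Proposed new method: chromone-carbonyl-directed, Ir-catalysed C5–H borylation with oxidation in the same flask; the phenol is first masked as its O–Bpin ester 6 by dehydrocoupling with HBpin, then the Lewis-basic, ring-locked C4=O (held syn to H-5) binds the Ir(III) tris(boryl) species that the monodentate AsPh3 ligand leaves with two open sites, so C–H cleavage can occur only at C5 through a five-membered iridacycle (C3–H would need a four-membered ring, the other C–H bonds are out of reach, and undirected borylation is slow with this ligand set), C–B reductive elimination gives 7, and peroxide-induced 1,2-shift of the aryl group from boron to oxygen followed by hydrolysis of both borate esters of 8 gives the 5-OH without exposing the electron-rich rings to a strong oxidant; the closest known reactions are the Ir/monodentate-ligand ortho-C–H borylation of simple aryl ketones and benzoates, carbonyl-directed C5–H functionalisation of chromones by Ru/Rh/Ir cyclometalation, and in-situ O-borylation of phenols as a traceless mask in Ir borylation, none shown for the C5–H bond of a flavone; no stereocentre is formed.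

**Compound list**
1 | 1-(2-hydroxy-3,4-dimethoxyphenyl)ethan-1-one (2'-hydroxy-3',4'-dimethoxyacetophenone) | CC(=O)c1ccc(OC)c(OC)c1O | starting material
2 | 4-hydroxy-2,3-dimethoxybenzaldehyde | O=Cc1ccc(O)c(OC)c1OC | starting material
3 | (E)-1-(2-hydroxy-3,4-dimethoxyphenyl)-3-(4-hydroxy-2,3-dimethoxyphenyl)prop-2-en-1-one | COc1ccc(C(=O)/C=C/c2ccc(O)c(OC)c2OC)c(O)c1OC | intermediate
4 | rac-2-(4-hydroxy-2,3-dimethoxyphenyl)-7,8-dimethoxychroman-4-one (racemic flavanone, not isolated) | COc1ccc2C(=O)CC(c3ccc(O)c(OC)c3OC)Oc2c1OC | intermediate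
5 | 2-(4-hydroxy-2,3-dimethoxyphenyl)-7,8-dimethoxy-4H-chromen-4-one (4'-hydroxy-7,8,2',3'-tetramethoxyflavone) | COc1ccc2c(=O)cc(-c3ccc(O)c(OC)c3OC)oc2c1OC | intermediate
6 | 2-[2,3-dimethoxy-4-[(4,4,5,5-tetramethyl-1,3,2-dioxaborolan-2-yl)oxy]phenyl]-7,8-dimethoxy-4H-chromen-4-one (not isolated) | COc1ccc2c(=O)cc(-c3ccc(OB4OC(C)(C)C(C)(C)O4)c(OC)c3OC)oc2c1OC | intermediate
7 | 2-[2,3-dimethoxy-4-[(4,4,5,5-tetramethyl-1,3,2-dioxaborolan-2-yl)oxy]phenyl]-7,8-dimethoxy-5-(4,4,5,5-tetramethyl-1,3,2-dioxaborolan-2-yl)-4H-chromen-4-one (not isolated) | COc1cc(B4OC(C)(C)C(C)(C)O4)c2c(=O)cc(-c3ccc(OB5OC(C)(C)C(C)(C)O5)c(OC)c3OC)oc2c1OC | intermediate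
8 | 2-[2,3-dimethoxy-4-[(4,4,5,5-tetramethyl-1,3,2-dioxaborolan-2-yl)oxy]phenyl]-7,8-dimethoxy-5-[(4,4,5,5-tetramethyl-1,3,2-dioxaborolan-2-yl)oxy]-4H-chromen-4-one (not isolated) | COc1cc(OB4OC(C)(C)C(C)(C)O4)c2c(=O)cc(-c3ccc(OB5OC(C)(C)C(C)(C)O5)c(OC)c3OC)oc2c1OC | intermediate
9 | 5-hydroxy-2-(4-hydroxy-2,3-dimethoxyphenyl)-7,8-dimethoxy-4H-chromen-4-one (5,4'-dihydroxy-7,8,2',3'-tetramethoxyflavone) | COc1cc(O)c2c(=O)cc(-c3ccc(O)c(OC)c3OC)oc2c1OC | target

**Total step count:** 3. **Longest linear sequence:** 3 (from 1 or 2).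

**Steps most likely to fail**

Step 3 (the proposed new step). The risks are no turnover on the flavone, or competing borylation at C5' next to the O–Bpin group. The fallback uses known chemistry and buys the C5 oxygen with the A ring instead of installing it. It sets out from aldehyde 2 and comes back to the route at target 9. Aldehyde 2 is condensed (50% aq KOH, EtOH, rt) with the dearer catalogue ketone 1-(2-hydroxy-3,4,6-trimethoxyphenyl)ethan-1-one F1 to give (E)-1-(2-hydroxy-3,4,6-trimethoxyphenyl)-3-(4-hydroxy-2,3-dimethoxyphenyl)prop-2-en-1-one F2. I2 (cat.) in DMSO at 130 °C closes this through rac-2-(4-hydroxy-2,3-dimethoxyphenyl)-5,7,8-trimethoxychroman-4-one F3 to 2-(4-hydroxy-2,3-dimethoxyphenyl)-5,7,8-trimethoxy-4H-chromen-4-one F4. BCl3 in CH2Cl2 at −20 → 0 °C then cleaves only the 5-OMe group, which is activated by chelation to the C4 carbonyl, and gives 9.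

Step 1. The 4-oxido aldehyde is a poor electrophile in base, so conversion may stall. The fallback masks the phenol; it sets out from aldehyde 2 and comes back at chalcone 3. Aldehyde 2 is protected (MOMCl, iPr2NEt, CH2Cl2) as 2,3-dimethoxy-4-(methoxymethoxy)benzaldehyde F5. Condensation with 1 (KOH, EtOH, rt) gives (E)-1-(2-hydroxy-3,4-dimethoxyphenyl)-3-[2,3-dimethoxy-4-(methoxymethoxy)phenyl]prop-2-en-1-one F6. The MOM group is removed with 3 M HCl in MeOH at 50 °C to return chalcone 3; any flavanone 4 formed in the acid is carried into step 2, where it is the intermediate anyway.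

Step 2. The risks are ring iodination of the electron-rich phenol or incomplete dehydrogenation. The fallback separates ring closure from oxidation; it sets out from chalcone 3 and comes back at flavone 5. Chalcone 3 is cyclised without oxidant (NaOAc, EtOH, reflux) to flavanone 4, which is isolated. Flavanone 4 is then dehydrogenated by Pd-catalysed aerobic α,β-dehydrogenation (Pd(TFA)2, DMSO as ligand, O2, AcOH, 80 °C; Pd enolate then β-hydride elimination) to give 5. No new compounds are made.

**Further compounds**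
F1 | step 3 | 1-(2-hydroxy-3,4,6-trimethoxyphenyl)ethan-1-one | CC(=O)c1c(O)c(OC)c(OC)cc1OC
F2 | step 3 | (E)-1-(2-hydroxy-3,4,6-trimethoxyphenyl)-3-(4-hydroxy-2,3-dimethoxyphenyl)prop-2-en-1-one | COc1cc(OC)c(C(=O)/C=C/c2ccc(O)c(OC)c2OC)c(O)c1OC
F3 | step 3 | rac-2-(4-hydroxy-2,3-dimethoxyphenyl)-5,7,8-trimethoxychroman-4-one | COc1cc(OC)c2C(=O)CC(c3ccc(O)c(OC)c3OC)Oc2c1OC
F4 | step 3 | 2-(4-hydroxy-2,3-dimethoxyphenyl)-5,7,8-trimethoxy-4H-chromen-4-one | COc1cc(OC)c2c(=O)cc(-c3ccc(O)c(OC)c3OC)oc2c1OC
F5 | step 1 | 2,3-dimethoxy-4-(methoxymethoxy)benzaldehyde | COCOc1ccc(C=O)c(OC)c1OC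
F6 | step 1 | (E)-1-(2-hydroxy-3,4-dimethoxyphenyl)-3-[2,3-dimethoxy-4-(methoxymethoxy)phenyl]prop-2-en-1-one | COCOc1ccc(/C=C/C(=O)c2ccc(OC)c(OC)c2O)c(OC)c1OC
F0 | step 2 | none | none
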